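## Structural features

The target is a flavone: a benzo ring A fused to a 4H-pyran-4-one ring C, with a phenyl ring B attached at C2 through one aryl–vinyl single bond. It has no stereocenter and no other element of chirality, so nothing has to be controlled in space. The difficulty lies in the oxygen pattern. Ring A is fully substituted (OH at C5, OMe at C6, C7 and C8), ring C carries OMe at C3, and ring B is a symmetric 3',5'-dihydroxy-4'-methoxyphenyl group, so three of eight oxygens must end as free phenols among five methyl ethers. The fragile features are the electron-rich, oxidisable polyphenol rings, the C5 hydroxyl chelated to the C4 carbonyl, and the C3 methyl enol ether, which a Lewis acid able to cleave an ether beside the carbonyl would also attack. Late selective methylation or demethylation is therefore best avoided. The pentasubstituted ring A, whose single free carbon must become the attachment point of C4, is the hardest piece to assemble. The key step uses the fact that C2 (bearing ring B) and C3 (bearing OMe) are the two carbons of a 1-aryl-2-methoxyethyne, while C4 and O1 are the formyl carbon and phenol oxygen of a ring A salicylaldehyde.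

## Logic of the disconnections

**17 back to 16.** The three O–CH2Ph bonds at O5, O3' and O5' are cut. Only the three phenols need masking, and one group that falls under neutral reduction spares the five methyl ethers and the C3 enol ether. The gain is that all earlier compounds are neutral, non-chelating and resistant to oxidation. The demand is that hydrogenolysis leaves the C2=C3 bond of the pyranone alone.

**16 back to 8 and 15.** The C4–C3 and O1–C2 bonds of ring C are cut. This is the most convergent cut: it gives a ring A piece and a ring B piece that already carry all eight oxygens in their final state, and it removes the only heterocycle. The demand is high: the formyl C–H of 8 must be activated, 15 must insert with the acyl group going to the methoxy-bearing carbon, and the acid-sensitive ynol ether must survive oxidative conditions.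

**15 back to 13.** The two π bonds of the alkyne are traced to the C=O and the neighbouring CH2 of a ketone, by way of 14. The reason is handling: 15 is hydrolytically labile, whereas 13 is robust and can be converted just before use. The demand is an enol derivative with hydrogen anti to the leaving group, which lithium chelation by the α-methoxy oxygen should supply.

**13 back to 12, and 12 back to 10 and 11.** The bond between the ring B carbonyl carbon and the methoxy-bearing carbon is cut, after an ester group has been placed on that carbon as a removable activator. This reduces 13 to a benzoate and a two-carbon piece that already holds the future C3 oxygen as its methyl ether. The demand is a crossed acylation that outruns self-condensation of 11, followed by loss of the ester carbon without retro-Claisen cleavage.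

**10 back to 9.** The two aryl O–benzyl bonds and the ester O–benzyl bond are cut. All three acidic sites are alkylated in one operation, and the ester formed is the acyl donor for the next step. The demand is only complete alkylation.

**8 back to 7.** One O–benzyl bond is cut. The second phenol is masked so that only one phenoxide can bind the metal in the key step and the electron-rich ring is less easily oxidised. Since 7 is symmetric, it does not matter which hydroxyl reacts, but the forward step must stop after one alkylation. The hydrogen bond of the remaining hydroxyl to the formyl group should ensure this.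

**7 back to 5.** The aryl–CHO bond is cut. The formyl carbon goes onto the only free ring position, so no regiochemical question arises. The demand is a formylation that tolerates two free phenols; 6 is its primary product.

**5 back to 3, and 3 back to 1.** Two aryl C–O bonds are cut back to C–Br (by way of 4), and the two C–Br bonds back to C–H (by way of 2). The outer methoxy groups of 1 direct electrophiles to exactly the two positions that must become oxygen-bearing. The demands are a clean meta-dibromination and a double C–O coupling on an electron-rich arene.

## Other disconnections considered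

**Alternative 1:** The cut is the O1–C2 bond of ring C together with a change of ring size. The flavonol 3-hydroxy-5,6,7,8,4'-pentamethoxy-3',5'-bis(methanesulfonyloxy)flavone A1 is traced to the aurone dibromide A2, which comes from bromine addition to the aurone A3. In the forward direction, ethanolic KOH would open the five-membered ring of A2 at its O–C2 bond, and the phenoxide would reclose on the benzylic carbon to give the six-membered ring with the C3 oxygen in place (Auwers flavonol synthesis).
- In its favour: the ring-forming event is long established, needs no metal, and involves no alkyne insertion whose orientation must be trusted. On this point of regiochemical certainty it is the better plan, and it avoids any acid-sensitive ynol ether.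
- Against it here: A1 is three adjustments away from the target pattern. The C3 hydroxyl must be methylated, the two mesylates removed, and the C5 methyl ether cleaved selectively beside the C3 methyl ether, which flanks the same carbonyl and can bind the same Lewis acid. The aryl mesylates, needed to deactivate ring B during bromination of A3, are themselves at risk in hot ethanolic KOH.
- Comparison: on structure, the chosen plan places every oxygen in its final form before ring closure, whereas A1 needs correction at three kinds of oxygen. On mechanism, an ionic ring opening and reclosure stands against an organometallic C–H annulation, and the ionic sequence has the stronger precedent. On step economy, three steps would follow the key step, against one in the chosen plan.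

**Alternative 2:** The cut is the C4–C4a bond, with the C3 oxygen introduced as a ketone. The racemic chroman-3-one 2-[3,5-bis(benzyloxy)-4-methoxyphenyl]-5-(benzyloxy)-6,7,8-trimethoxychroman-3-one A4 is traced to the aryl propargyl ether A5. In the forward direction, the monovalent gold complex Ph3PAuNTf2 and 3,5-dichloropyridine N-oxide would oxidise the terminal alkyne of A5 to an α-oxo gold carbene, which would attack the only free ring A carbon and close ring C.
- In its favour: ring closure can occur at only one arene position, the conditions are mild, and A5 is built by simple etherification. On certainty of the site of ring closure it is the equal or the better of the chosen plan.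
- Against it here: A4 has the wrong oxidation level. C4 is a CH2 group and C2 is sp3, so oxidation at C4 to reach the flavonol level and then O-methylation would still be needed before debenzylation. A stereocenter is created at C2 only to be destroyed. The doubly activated (benzylic and propargylic) C–O bond of A5 may ionise under the Lewis-acidic catalyst, and the carbene may be intercepted by the ether oxygen or oxidised a second time.
- Comparison: on structure, the chosen plan delivers ring C at the final oxidation level and A4 does not. On mechanism, both rely on late-transition-metal catalysis with an external oxidant, and the gold step is closer to established substrate classes. On step economy, at least three steps would follow the key step, against one.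

**Alternative 3:** The cut is the O1–C8a bond, with ring A taken back to a quinone. The flavone 3',5'-bis(benzyloxy)-5,8-dihydroxy-3,6,7,4'-tetramethoxyflavone A6 is traced to the acylquinone diketone A7. In the forward direction, the enol oxygen of the 2-methoxy-1,3-diketone of A7 would add to the quinone carbon next to the acyl-bearing carbon (intramolecular oxa-Michael addition), and tautomerisation would give the hydroquinone ring of A6.
- In its favour: the aryl C–O bond forms without a pre-installed phenol, no metal is needed, and the C5 hydroxyl emerges free and already distinguished from the C8 hydroxyl by its hydrogen bond to the carbonyl. On protecting-group economy at O5 it is the better plan, since ring A needs no benzyl group.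
- Against it here: the C8 oxygen arrives as a free hydroxyl and must be methylated selectively. A7 is a strongly electrophilic and oxidising acylquinone that carries an easily enolised diketone and electron-rich benzyl ethers, so generating it by oxidation and keeping it from redox side reactions is delicate. Making the diketone already requires a ring A ketone, from which a conventional cyclodehydration onto a phenol would be available without the redox detour.
- Comparison: on structure, both plans place the C3 methoxy group before ring closure, but A6 needs one more methylation. On mechanism, a polar conjugate addition stands against a C–H annulation, and the polar step is simpler in principle but depends on a sensitive intermediate. On step economy, two steps would follow the key step, against one, and the route to A7 is not shorter than the routes to 8 and 15.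

Key step: step 9

## Remarks on the chemistry (assumptions)

- The atom mapping of 8, 15 and 16 onto 17 was checked position by position, and no structure needed correction.
- 6 is written as its chloride; in the flask the counter-ion may be dichlorophosphate, which does not change the outcome.
- Partly benzylated or partly debenzylated species of steps 5 and 10 form in no fixed order and are not numbered; catalyst-bound rhodium species of step 9 are not numbered either.

## Route

Step 1
Reactants: 1 1,2,3-trimethoxybenzene
Product: 3 1,5-dibromo-2,3,4-trimethoxybenzene, via 1-bromo-2,3,4-trimethoxybenzene 2 (not isolated)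
Conditions: NBS (2.1 equiv), MeCN, 0 °C to rt, dark
Reagents that add atoms: N-bromosuccinimide, O=C1CCC(=O)N1Br
Why: Electrophilic aromatic bromination; the outer methoxy groups direct ortho and para to C4 and C6, whereas C5 is activated only by the central methoxy group, which is twisted out of conjugation, so the second bromine should enter meta to the first.

Step 2
Reactants: 3 1,5-dibromo-2,3,4-trimethoxybenzene
Product: 5 4,5,6-trimethoxybenzene-1,3-diol, via 5-bromo-2,3,4-trimethoxyphenol 4 (not isolated)
Conditions: Pd2(dba)3 (2 mol%), tBuXPhos (8 mol%), KOH (6 equiv), 1,4-dioxane/H2O 1:1, 100 °C, Ar; then degassed aq. HCl, 0 °C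
Reagents that add atoms: potassium hydroxide, [K+].[OH-]
Why: Palladium-catalysed hydroxylation of aryl bromides (C–O cross-coupling with hydroxide); the bulky biaryl phosphine allows oxidative addition of zerovalent palladium to the electron-rich, ortho-substituted C–Br bonds and C–O reductive elimination from the arylpalladium hydroxide. The electron-rich diol 5 is air-sensitive and is carried into step 3 without storage.

Step 3
Reactants: 5 4,5,6-trimethoxybenzene-1,3-diol
Product: 7 2,6-dihydroxy-3,4,5-trimethoxybenzaldehyde, via iminium chloride 6 (not isolated)
Conditions: POCl3 (1.2 equiv), DMF (3 equiv), MeCN, 0 °C to rt; then H2O, 50 °C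
Reagents that add atoms: N,N-dimethylformamide, CN(C)C=O (formyl carbon of 7 and the NMe2 group of 6); phosphoryl chloride, O=P(Cl)(Cl)Cl (chloride of 6 only); water, O (carbonyl oxygen of 7)
Why: Vilsmeier–Haack formylation; the chloroiminium ion attacks the only free ring carbon, which is ortho to both hydroxyl groups and strongly activated, and aqueous hydrolysis of 6 (and of any O-formate) gives the aldehyde.

Step 4
Reactants: 7 2,6-dihydroxy-3,4,5-trimethoxybenzaldehyde
Product: 8 2-(benzyloxy)-6-hydroxy-3,4,5-trimethoxybenzaldehyde
Conditions: BnBr (1.05 equiv), K2CO3 (1.1 equiv), acetone, rt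
Reagents that add atoms: benzyl bromide, BrCc1ccccc1
Why: Williamson ether synthesis; the two hydroxyl groups are equivalent, and after one is benzylated the other is held in a strong hydrogen bond to the formyl oxygen and is much less acidic and nucleophilic, so one equivalent of halide with a weak base should stop at the monoether, as is usual for 2,6-dihydroxyaryl carbonyl compounds.

Step 5
Reactants: 9 3,5-dihydroxy-4-methoxybenzoic acid
Product: 10 benzyl 3,5-bis(benzyloxy)-4-methoxybenzoate
Conditions: BnBr (3.3 equiv), K2CO3 (4 equiv), DMF, 60 °C
Reagents that add atoms: benzyl bromide, BrCc1ccccc1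
Why: Exhaustive O-alkylation (Williamson ether synthesis and carboxylate alkylation) of both phenols and the acid in one operation; the benzyl ester then serves as the acyl donor of step 6, so no separate esterification is needed.

Step 6
Reactants: 10 benzyl 3,5-bis(benzyloxy)-4-methoxybenzoate; 11 ethyl methoxyacetate
Product: 12 ethyl 3-[3,5-bis(benzyloxy)-4-methoxyphenyl]-2-methoxy-3-oxopropanoate (racemic)
Conditions: LiN(iPr)2 (2.5 equiv), 11 (1.5 equiv), THF, −78 °C; then 10, −78 °C to 0 °C; aq. NH4Cl
Reagents that add atoms: none
Why: Crossed Claisen condensation; 11 is fully converted into its lithium enolate before the non-enolisable benzoate is added, which suppresses self-condensation, and deprotonation of the product by the excess base drives the acylation and shields 12 from transesterification and retro-Claisen cleavage. The new stereocenter is configurationally labile, so 12 is racemic, and it is removed in step 7.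

Step 7
Reactants: 12 ethyl 3-[3,5-bis(benzyloxy)-4-methoxyphenyl]-2-methoxy-3-oxopropanoate
Product: 13 1-[3,5-bis(benzyloxy)-4-methoxyphenyl]-2-methoxyethan-1-one
Conditions: LiCl (cat.), H2O (3 equiv), DMSO, 140 °C
Reagents that add atoms: none
Why: Krapcho dealkoxycarbonylation; in wet DMSO the activated ester is cleaved and the β-keto carboxylate loses CO2 under neutral conditions, which avoids the retro-Claisen cleavage that aqueous hydroxide could cause and leaves the benzyl ethers intact.

Step 8
Reactants: 13 1-[3,5-bis(benzyloxy)-4-methoxyphenyl]-2-methoxyethan-1-one
Product: 15 1,3-bis(benzyloxy)-2-methoxy-5-(methoxyethynyl)benzene, via (Z)-enol triflate 14 (not isolated)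
Conditions: LiN(SiMe3)2 (1.1 equiv), THF, −78 °C; PhNTf2 (1.1 equiv), −78 °C to rt; then KOtBu (2.5 equiv), −78 °C to 0 °C; aq. NaHCO3; Et3N-deactivated silica
Reagents that add atoms: N-phenylbis(trifluoromethanesulfonimide), O=S(=O)(N(c1ccccc1)S(=O)(=O)C(F)(F)F)C(F)(F)F (CF3SO2 group of 14 only; none of it remains in 15)
Why: Enol triflate elimination route from α-alkoxy ketones to ynol ethers; lithium chelation by the α-methoxy oxygen should give the (Z)-enolate, O-triflation then gives 14 with hydrogen anti to the triflate, and KOtBu effects anti-E2 loss of triflic acid. The product is stable to base and is kept away from acid.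

Step 9
Reactants: 8 2-(benzyloxy)-6-hydroxy-3,4,5-trimethoxybenzaldehyde; 15 1,3-bis(benzyloxy)-2-methoxy-5-(methoxyethynyl)benzene
Product: 16 5,3',5'-tris(benzyloxy)-3,6,7,8,4'-pentamethoxyflavone [5-(benzyloxy)-2-[3,5-bis(benzyloxy)-4-methoxyphenyl]-3,6,7,8-tetramethoxy-4H-chromen-4-one]
Conditions: [Cp*RhCl2]2 (2.5 mol%), Cu(OAc)2 (anhydrous, 2.2 equiv), Na2CO3 (2 equiv), 4 Å MS, toluene, 90 °C, Ar; 15 (1.5 equiv) added over 4 h
Reagents that add atoms: none
Why: Proposed new method: the phenoxide of 8 binds trivalent rhodium formed from [Cp*RhCl2]2 and acetate, the neighbouring formyl C–H is cleaved by acetate-assisted metalation to a five-membered acyl rhodacycle, 15 inserts into the Rh–acyl bond to give a seven-membered oxarhodacycle, and C–O reductive elimination releases 16 and monovalent rhodium, which Cu(OAc)2 reoxidises. The closest known reaction type is the rhodium/copper oxidative annulation of salicylaldehydes with diaryl and aryl alkyl alkynes to 2,3-disubstituted chromones; an ynol ether has not been shown as the alkyne in this annulation, hence the label. Ring C closes in a formal [4+2] oxidative annulation, the six-membered ring arising by reductive elimination between the phenoxide oxygen and the alkenyl carbon of the seven-membered metallacycle. No stereocenter is formed. The step needs one orientation of insertion, acyl to the methoxy-bearing carbon and rhodium to the aryl-bearing carbon: the ynol ether is polarised with its oxygen-bearing carbon electrophilic and its aryl-bearing carbon nucleophilic, so the migrating acyl group should go to the former, and the aryl group stabilises the Rh–C bond at the latter, as it does for aryl alkyl alkynes. Ring A has no aryl C–H, so only the formyl C–H can be activated, and the benzyl group on the second oxygen leaves a single phenoxide to bind the metal. Na2CO3 and molecular sieves remove acetic acid and water, slow addition keeps the concentration of the acid-sensitive 15 low, and the methyl ynol ether has no β-hydrogen in its alkyl group and so cannot fragment to a ketene on heating.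

Step 10
Reactants: 16 5,3',5'-tris(benzyloxy)-3,6,7,8,4'-pentamethoxyflavone
Product: 17 5,3',5'-trihydroxy-3,6,7,8,4'-pentamethoxyflavone [2-(3,5-dihydroxy-4-methoxyphenyl)-5-hydroxy-3,6,7,8-tetramethoxy-4H-chromen-4-one]
Conditions: H2 (1 atm), 10% Pd/C, EtOAc/MeOH 1:1, rt
Reagents that add atoms: none
Why: Catalytic hydrogenolysis of aryl benzyl ethers; the three O–CH2Ph bonds are cleaved under neutral conditions that should leave the five methyl ethers and the tetrasubstituted, conjugated C2=C3 bond of the chromone untouched, provided the reaction is stopped once debenzylation is complete.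

## Compound list

1 | 1,2,3-trimethoxybenzene | COc1cccc(OC)c1OC | starting material
2 | 1-bromo-2,3,4-trimethoxybenzene | COc1ccc(Br)c(OC)c1OC | intermediate (not isolated)
3 | 1,5-dibromo-2,3,4-trimethoxybenzene | COc1c(Br)cc(Br)c(OC)c1OC | intermediate
4 | 5-bromo-2,3,4-trimethoxyphenol | COc1c(O)cc(Br)c(OC)c1OC | intermediate (not isolated)
5 | 4,5,6-trimethoxybenzene-1,3-diol | COc1c(O)cc(O)c(OC)c1OC | intermediate
6 | N-[(2,6-dihydroxy-3,4,5-trimethoxyphenyl)methylidene]-N-methylmethanaminium chloride | C[N+](C)=Cc1c(O)c(OC)c(OC)c(OC)c1O.[Cl-] | intermediate (not isolated)
7 | 2,6-dihydroxy-3,4,5-trimethoxybenzaldehyde | O=Cc1c(O)c(OC)c(OC)c(OC)c1O | intermediate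
8 | 2-(benzyloxy)-6-hydroxy-3,4,5-trimethoxybenzaldehyde | O=Cc1c(O)c(OC)c(OC)c(OC)c1OCc1ccccc1 | intermediate
9 | 3,5-dihydroxy-4-methoxybenzoic acid | COc1c(O)cc(C(=O)O)cc1O | starting material
10 | benzyl 3,5-bis(benzyloxy)-4-methoxybenzoate | COc1c(OCc2ccccc2)cc(C(=O)OCc2ccccc2)cc1OCc1ccccc1 | intermediate
11 | ethyl methoxyacetate | CCOC(=O)COC | starting material
12 | ethyl 3-[3,5-bis(benzyloxy)-4-methoxyphenyl]-2-methoxy-3-oxopropanoate (racemic) | CCOC(=O)C(OC)C(=O)c1cc(OCc2ccccc2)c(OC)c(OCc2ccccc2)c1 | intermediate
13 | 1-[3,5-bis(benzyloxy)-4-methoxyphenyl]-2-methoxyethan-1-one | COCC(=O)c1cc(OCc2ccccc2)c(OC)c(OCc2ccccc2)c1 | intermediate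
14 | (Z)-1-[3,5-bis(benzyloxy)-4-methoxyphenyl]-2-methoxyethenyl trifluoromethanesulfonate | CO/C=C(\OS(=O)(=O)C(F)(F)F)c1cc(OCc2ccccc2)c(OC)c(OCc2ccccc2)c1 | intermediate (not isolated)
15 | 1,3-bis(benzyloxy)-2-methoxy-5-(methoxyethynyl)benzene | COC#Cc1cc(OCc2ccccc2)c(OC)c(OCc2ccccc2)c1 | intermediate
16 | 5,3',5'-tris(benzyloxy)-3,6,7,8,4'-pentamethoxyflavone | O=c1c(OC)c(-c3cc(OCc4ccccc4)c(OC)c(OCc4ccccc4)c3)oc2c(OC)c(OC)c(OC)c(OCc3ccccc3)c12 | intermediate
17 | 5,3',5'-trihydroxy-3,6,7,8,4'-pentamethoxyflavone | COc1c(O)cc(-c2oc3c(OC)c(OC)c(OC)c(O)c3c(=O)c2OC)cc1O | target

## Step count and least certain steps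

Total step count: 10. Longest linear sequence: 6 steps (steps 1, 2, 3, 4, 9, 10 from 1; equally steps 5, 6, 7, 8, 9, 10 from 9).

**Step 9 (key step, Proposed new method).**
- What may go wrong: 15 may be consumed by acid- or metal-promoted addition of acetic acid, adventitious water or the phenol of 8 before it inserts. Insertion may also occur in the opposite orientation, which would exchange the aryl and methoxy groups between C2 and C3. The acyl rhodium species may lose carbon monoxide.
- Fallback (known chemistry; sets out from 8 and 13, comes back at 16): protection of the phenol of 8 (MOMCl, iPr2NEt, CH2Cl2) would give 2-(benzyloxy)-3,4,5-trimethoxy-6-(methoxymethoxy)benzaldehyde F1. Aldol addition of the lithium enolate of 13 (LiN(iPr)2, THF, −78 °C) to it would give 1-[3,5-bis(benzyloxy)-4-methoxyphenyl]-3-[2-(benzyloxy)-3,4,5-trimethoxy-6-(methoxymethoxy)phenyl]-3-hydroxy-2-methoxypropan-1-one F2 as a mixture of racemic diastereomers. Dess–Martin oxidation would give 1-[3,5-bis(benzyloxy)-4-methoxyphenyl]-3-[2-(benzyloxy)-3,4,5-trimethoxy-6-(methoxymethoxy)phenyl]-2-methoxypropane-1,3-dione F3. HCl in MeOH at 50 °C would then remove the methoxymethyl group to give 1-[3,5-bis(benzyloxy)-4-methoxyphenyl]-3-[2-(benzyloxy)-6-hydroxy-3,4,5-trimethoxyphenyl]-2-methoxypropane-1,3-dione F4, which is not isolated. Its phenol oxygen adds to the ring B carbonyl, and loss of water gives 16. This is the classical cyclodehydration of a 1,3-diketone to a flavone.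

**Step 8.**
- What may go wrong: enol triflation may give the geometry with hydrogen syn to the leaving group, which eliminates slowly. The ynol ether may also be hydrated or add nucleophiles during work-up and chromatography.
- Fallback (sets out from 12 and 5, comes back at 17): thermal condensation of the β-keto ester 12 with the symmetric diol 5 (neat or in Ph2O, 240 °C, Ar; pyrone synthesis from a phenol and a β-keto ester) should acylate the only free ring carbon of 5 and close ring C through either of the equivalent hydroxyl groups. This would give 3',5'-bis(benzyloxy)-5-hydroxy-3,6,7,8,4'-pentamethoxyflavone F5 directly, and hydrogenolysis (H2, 10% Pd/C) of its two benzyl ethers would give 17. The ynol ether and the rhodium step are not needed on this path.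

**Step 2.**
- What may go wrong: the second C–O coupling may stall, because oxidative addition to the very electron-rich bromophenoxide derived from 4 is slow and reductive debromination can compete. The electron-rich diol may also be oxidised if air enters the hot basic mixture.
- Fallback (sets out from 3, comes back at 5): Miyaura borylation of both C–Br bonds of the neutral dibromide (B2pin2, Pd(dppf)Cl2, KOAc, dioxane, 90 °C) would give 2,2'-(4,5,6-trimethoxy-1,3-phenylene)bis(4,4,5,5-tetramethyl-1,3,2-dioxaborolane) F6, which can be purified. Oxidation of its C–B bonds (H2O2, NaOH, THF/H2O, 0 °C, Ar) would give 5, so that the C–O bonds form by 1,2-migration from boron and not by reductive elimination from palladium.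

**Step 4.**
- What may go wrong: alkylation may run on to the dibenzyl ether, or stop short and leave a mixture that is hard to separate.
- Fallback (sets out from 7, comes back at 8): exhaustive benzylation (BnBr in excess, K2CO3, DMF, 60 °C) would give 2,6-bis(benzyloxy)-3,4,5-trimethoxybenzaldehyde F7. MgBr2·OEt2 (1.1 equiv, toluene/Et2O, reflux) would then cleave one benzyl ether ortho to the formyl group under chelation control. The magnesium phenoxide chelate formed after the first cleavage should protect the second ether, giving 8.

**Step 6.**
- What may go wrong: 11 may self-condense during enolate formation, attack on the electron-rich benzoate may be sluggish, and the product may undergo retro-Claisen cleavage on work-up.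
- Fallback (sets out from 10, comes back at 13): conversion of the ester into the Weinreb amide (MeNHOMe·HCl, iPrMgCl, THF, −20 °C) would give 3,5-bis(benzyloxy)-N,4-dimethoxy-N-methylbenzamide F8. Addition of methoxymethyllithium (from Bu3SnCH2OMe and n-BuLi, THF, −78 °C) would give 13 directly through the stable tetrahedral chelate, bypassing 12 and step 7.

## Further compounds

F1 | step 9 | 2-(benzyloxy)-3,4,5-trimethoxy-6-(methoxymethoxy)benzaldehyde | O=Cc1c(OCOC)c(OC)c(OC)c(OC)c1OCc1ccccc1
F2 | step 9 | 1-[3,5-bis(benzyloxy)-4-methoxyphenyl]-3-[2-(benzyloxy)-3,4,5-trimethoxy-6-(methoxymethoxy)phenyl]-3-hydroxy-2-methoxypropan-1-one (racemic diastereomer mixture) | COC(C(O)c1c(OCOC)c(OC)c(OC)c(OC)c1OCc1ccccc1)C(=O)c1cc(OCc2ccccc2)c(OC)c(OCc2ccccc2)c1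
F3 | step 9 | 1-[3,5-bis(benzyloxy)-4-methoxyphenyl]-3-[2-(benzyloxy)-3,4,5-trimethoxy-6-(methoxymethoxy)phenyl]-2-methoxypropane-1,3-dione (racemic) | COC(C(=O)c1c(OCOC)c(OC)c(OC)c(OC)c1OCc1ccccc1)C(=O)c1cc(OCc2ccccc2)c(OC)c(OCc2ccccc2)c1
F4 | step 9 | 1-[3,5-bis(benzyloxy)-4-methoxyphenyl]-3-[2-(benzyloxy)-6-hydroxy-3,4,5-trimethoxyphenyl]-2-methoxypropane-1,3-dione (racemic) | COC(C(=O)c1c(O)c(OC)c(OC)c(OC)c1OCc1ccccc1)C(=O)c1cc(OCc2ccccc2)c(OC)c(OCc2ccccc2)c1
F5 | step 8 | 3',5'-bis(benzyloxy)-5-hydroxy-3,6,7,8,4'-pentamethoxyflavone | O=c1c(OC)c(-c3cc(OCc4ccccc4)c(OC)c(OCc4ccccc4)c3)oc2c(OC)c(OC)c(OC)c(O)c12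
F6 | step 2 | 2,2'-(4,5,6-trimethoxy-1,3-phenylene)bis(4,4,5,5-tetramethyl-1,3,2-dioxaborolane) | COc1c(B2OC(C)(C)C(C)(C)O2)cc(B2OC(C)(C)C(C)(C)O2)c(OC)c1OC
F7 | step 4 | 2,6-bis(benzyloxy)-3,4,5-trimethoxybenzaldehyde | O=Cc1c(OCc2ccccc2)c(OC)c(OC)c(OC)c1OCc1ccccc1
F8 | step 6 | 3,5-bis(benzyloxy)-N,4-dimethoxy-N-methylbenzamide | CON(C)C(=O)c1cc(OCc2ccccc2)c(OC)c(OCc2ccccc2)c1
A1 | alternative 1 | 3-hydroxy-5,6,7,8,4'-pentamethoxy-3',5'-bis(methanesulfonyloxy)flavone | O=c1c(O)c(-c3cc(OS(C)(=O)=O)c(OC)c(OS(C)(=O)=O)c3)oc2c(OC)c(OC)c(OC)c(OC)c12
A2 | alternative 1 | 2-bromo-2-{bromo[3,5-bis(methanesulfonyloxy)-4-methoxyphenyl]methyl}-4,5,6,7-tetramethoxy-1-benzofuran-3(2H)-one (racemic diastereomer mixture) | O=C1c2c(OC)c(OC)c(OC)c(OC)c2OC1(Br)C(Br)c1cc(OS(C)(=O)=O)c(OC)c(OS(C)(=O)=O)c1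
A3 | alternative 1 | (Z)-2-[3,5-bis(methanesulfonyloxy)-4-methoxybenzylidene]-4,5,6,7-tetramethoxy-1-benzofuran-3(2H)-one | O=C1c2c(OC)c(OC)c(OC)c(OC)c2O/C1=C\c1cc(OS(C)(=O)=O)c(OC)c(OS(C)(=O)=O)c1
A4 | alternative 2 | 2-[3,5-bis(benzyloxy)-4-methoxyphenyl]-5-(benzyloxy)-6,7,8-trimethoxychroman-3-one (racemic) | O=C1Cc2c(OCc3ccccc3)c(OC)c(OC)c(OC)c2OC1c1cc(OCc2ccccc2)c(OC)c(OCc2ccccc2)c1
A5 | alternative 2 | 1-(benzyloxy)-5-{[1-(3,5-bis(benzyloxy)-4-methoxyphenyl)prop-2-yn-1-yl]oxy}-2,3,4-trimethoxybenzene (racemic) | C#CC(Oc1cc(OCc2ccccc2)c(OC)c(OC)c1OC)c1cc(OCc2ccccc2)c(OC)c(OCc2ccccc2)c1
A6 | alternative 3 | 3',5'-bis(benzyloxy)-5,8-dihydroxy-3,6,7,4'-tetramethoxyflavone | O=c1c(OC)c(-c3cc(OCc4ccccc4)c(OC)c(OCc4ccccc4)c3)oc2c(O)c(OC)c(OC)c(O)c12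
A7 | alternative 3 | 1-[3,5-bis(benzyloxy)-4-methoxyphenyl]-3-(4,5-dimethoxy-3,6-dioxocyclohexa-1,4-dien-1-yl)-2-methoxypropane-1,3-dione (racemic) | COC(C(=O)C1=CC(=O)C(OC)=C(OC)C1=O)C(=O)c1cc(OCc2ccccc2)c(OC)c(OCc2ccccc2)c1
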